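| flask | starting material | coupling partner | target | time |
|---|---|---|---|---|
| Tuesday's | 0.400 M | 1.00 M |  |  |
| Thursday's | 0.240 M | 0.840 M |  |  |
| Saturday's | 0.400 M | 1.00 M | 0.120 M |  |
| Sunday's | 0.400 M | 1.50 M |  |  |
| Wednesday's | 0.400 M | 2.40 M |  | 80 s |

| run | time / s | [target] / M |
|---|---|---|
| Tuesday's run | 3.2 | 0.0118 |
| Tuesday's run | 7.2 | 0.0227 |
| Tuesday's run | 16 | 0.0435 |
| Tuesday's run | 36 | 0.0704 |
| Tuesday's run | 80 | 0.0907 |
| Thursday's run | 3.2 | 0.0039 |
| Thursday's run | 7.2 | 0.0116 |
| Thursday's run | 16 | 0.0235 |
| Thursday's run | 36 | 0.0425 |
| Thursday's run | 80 | 0.0578 |
| Saturday's run | 3.2 | 0.1290 |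
| Saturday's run | 7.2 | 0.1400 |
| Saturday's run | 16 | 0.1556 |
| Saturday's run | 36 | 0.1731 |
| Saturday's run | 80 | 0.1768 |
| Sunday's run | 3.2 | 0.0185 |
| Sunday's run | 7.2 | 0.0348 |
| Sunday's run | 16 | 0.0614 |
| Sunday's run | 36 | 0.0945 |
| Sunday's run | 80 | 0.1076 |

(scatter of a reading: 0.001 M)

1. how the opening rate goes with [coupling partner] round the charge of the Tuesday's run: the exponent of the rate at two percent of starting material gone to target
2. how the opening rate goes with [starting material] round the charge of the Tuesday's run: the exponent of the rate at two percent of starting material gone to target (one fixed amount of target, the same in the runs compared)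
3. target in the Wednesday's run at 80 s, as a share of the starting material charged

- Overall: starting material + coupling partner -> target.
- Constant volume, constant temperature.
- An order is taken over about fifteen percent of the charge, up and down.

Saturday's flask was charged like Tuesday's, plus 0.120 M of target, so read that pair first. By 80 s, Tuesday's flask shows 0.0907 M, while Saturday's has gained 0.0568 M. If the making was the same in both, the shortfall of 0.0339 M is charged target that has been destroyed. You can call this loss wear, and treat it as pseudo-first-order in target at a given partner level. The wear constant, the fraction of target lost per second per molar of charged coupling partner, is then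

wear constant = ln(target charged / target surviving) / (time × partner) = 0.00415 M⁻¹ s⁻¹

The orders I read from the readings at 7.2 s, in logarithms. Sunday over Tuesday gives a partner order of 1.05. Removing that factor from Thursday over Tuesday leaves a starting-material order of 0.955, a noisy reading.

Now draw Wednesday's curve. Scaling Tuesday's opening chord by the partner order gives a slope of

0.00793 M s⁻¹

Tuesday's readings pass half their last value near 16 s, so I give the target an age of 64.0 s at the last reading. Adding the wear back gives my estimate of the target made:

Tuesday 0.118 M, Sunday 0.160 M, exponent in partner 0.749

If that exponent holds up to Wednesday's charge, I estimate 0.228 M made in Wednesday's flask, and the slope reaches that amount at a knee near 28.7 s. That is sooner than the wear clock of 100 s. My estimate of Wednesday's level at 80 s is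

0.120 M, or 30.1% of the charge.

The forecast gives a partner order of 1.1 (0.9 to 1.3), a starting-material order of 0.8 (0.55 to 1.05) and a share of 30% (27% to 34%) for Wednesday's flask, on the ground that “So the system is dying, not running out of reagent.” My starting-material order is higher than its 0.8, and my share, reached by another route, lies close to its 30%.

The simulation gives a partner order of 1.1, a starting-material order of 1.0, and target in Wednesday's run at 80 s of 27.3% of the starting material charged.

    starting material + coupling partner → target (0.009720 M⁻¹ s⁻¹)
    starting material + coupling partner → side product (0.003330 M⁻¹ s⁻¹)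
    2 starting material → homo dimer (0.03480 M⁻¹ s⁻¹)
    target + coupling partner → side product (0.004800 M⁻¹ s⁻¹)

Where two percent of Tuesday's starting material have turned, the rate stood at 0.0017 M s⁻¹ in Thursday's run and 0.0035 M s⁻¹ in Tuesday's. Counted on the charged partner, the wear constant puts the loss of target in Wednesday's flask at 80 s at 0.00109 M s⁻¹. At Sunday's last reading the same product gives 6.70 × 10⁻⁴ M s⁻¹, more than the net climb of that flask's last two readings, 2.98 × 10⁻⁴ M s⁻¹.

The readings are simulated with constants of no real substance; scatter was added.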